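Plan (carotenoid numbering: ring carbons C1–C6, chain C7–C15, primes for the second half)
1. Retrosynthesis cuts C10=C11 and C10'=C11' (twofold Wittig) into two C14 aldehydes and a C12 bis-phosphonium salt, then C8=C9 (Wittig), then C6=C7 with C7–C8 (two-carbon formyl-olefination of a C6 ketone), and last, in the ring, C2–C3 together with C4=C5.
2. Forward: the ring is made first by a (4+2) union of a four-carbon ketone homoenolate (C5, C6, C1, C2) with glyoxal mono-acetal (C3, C4). The exocyclic C6=C7 bond and the chain to C10 follow, and two such halves are joined on the central C12 unit.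
3. Enabling feature: in each cyclohexene ring the carbinol C3 and C6 (a ketone until step 3) are 1,4-related through the quaternary C1(CH3)2, a homoaldol pattern, and C4=C5 is the α,β-bond of that ketone, an aldol-condensation pattern. Because C1 bears no hydrogen, a metal on C2 cannot β-eliminate and C5 is the only enolisable carbon.
4. Stereochemistry: the only stereocenters (C3 and C3', both S) are set in the key step by a chiral titanium TADDOLate. The E double bonds come from stabilised-ylide Wittig reactions, trans-reduction of propargylic alcohols and a final thermal equilibration to the all-E (6E,6'E) polyene.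

Key step: step 2

Assumption: (R,R)-TADDOL is taken to keep its usual Si-face selectivity with aldehyde 4, and the 6E/6Z and chain E/Z isomers are taken to equilibrate thermally towards the all-E isomer, as is general for carotenoids.

Step 1
Reactants: 1 3-bromo-2,2-dimethylpropanoic acid
Product: 3 1-bromo-2,2-dimethylpentan-3-one, via acid chloride 2 (not isolated)
Conditions: (COCl)2, cat. DMF, CH2Cl2, 0 °C to rt, evaporate; EtMgBr (1.05 equiv), Fe(acac)3 (3 mol%), THF, −78 °C
Reagents that add atoms: ethylmagnesium bromide, CC[Mg]Br; oxalyl chloride, O=C(Cl)C(Cl)=O (its chlorine stays only in 2)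
Why: Acid chloride formation followed by the iron-catalysed ketone synthesis from an acid chloride and a Grignard reagent should stop at the ketone and leave the neopentyl C–Br bond untouched at −78 °C; no stereocenter is formed.

Step 2
Reactants: 3 1-bromo-2,2-dimethylpentan-3-one; 4 2,2-diethoxyacetaldehyde
Product: 8 (4S)-4-hydroxy-2,6,6-trimethylcyclohex-2-en-1-one, via zinc homoenolate 5 (not isolated), via titanium homoenolate 6 (not isolated), via hydroxy acetal 7 (not isolated)
Conditions: Zn dust (TMSCl-activated), LiCl, THF, 50 °C; ClTi(OiPr)3, toluene, −40 °C; 4, (R,R)-TADDOL (20 mol%), Ti(OiPr)4 (25 mol%), −40 to −20 °C; then 2 M aq HCl, THF, 40 °C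
Reagents that add atoms: none
Why: Proposed new method: zinc inserts into the neopentyl C–Br bond of 3 to give the carbonyl-chelated homoenolate 5 (β-elimination is impossible at the quaternary C1), exchange with ClTi(OiPr)3 gives the alkyltitanium 6, and this transfers C2 to the aldehyde carbon of 4 on the chiral titanium TADDOLate to form C2–C3, the closest known reaction types being the addition of zinc and titanium homoenolates to aldehydes and the TADDOLate-catalysed enantioselective addition of alkyltitanium triisopropoxides to aldehydes. The new stereocenter C3 is set by the catalyst, since (R,R)-TADDOLates direct alkyl transfer to the Si face of aldehydes, which here is the (S)-carbinol 7. Aqueous acid then hydrolyses the acetal, and the enol of the ethyl ketone attacks the freed aldehyde carbon C4 from C5 in a 6-(enolexo)-exo-trig aldol closure whose β-hydroxy ketone dehydrates to the C4=C5 enone, as in any acid-mediated aldol cyclisation of a 1,5-dicarbonyl compound. Chemoselectivity is needed between aldehyde and ketone and is secured by the aldehyde-selective alkyltitanium and by the doubly α-branched, internally coordinated ketone of 6. Regioselectivity of the closure is secured by the substrate, because C5 is the only enolisable position of the ketone and the aldehyde is the only electrophile, so that no ring other than the six-membered one can form. C3 is not involved in the closure, so its configuration should pass unchanged into 8.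

Step 3
Reactants: 8 (4S)-4-hydroxy-2,6,6-trimethylcyclohex-2-en-1-one; 9 (Z)-1-bromo-2-ethoxyethene
Product: 12 (2E)-2-[(4S)-4-hydroxy-2,6,6-trimethylcyclohex-2-en-1-ylidene]acetaldehyde, via vinyllithium 10 (not isolated), via enol ether diol 11 (not isolated)
Conditions: 9 (2.6 equiv), n-BuLi (2.5 equiv), THF, −78 °C; 8, −78 to −20 °C; then 1 M aq HCl, THF, 0 °C
Reagents that add atoms: water, O
Why: Bromine–lithium exchange gives the 2-ethoxyvinyllithium, of which one equivalent deprotonates the hydroxyl and a second adds 1,2 to the hindered enone carbonyl, and mild acid then ionises the tertiary allylic alcohol through the conjugated oxocarbenium ion and hydrolyses it to the dienal (two-carbon formyl-olefination of a ketone), the 6E geometry being the expected thermodynamic one and the C3 carbinol remaining untouched.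

Step 4
Reactants: 12 (2E)-2-[(4S)-4-hydroxy-2,6,6-trimethylcyclohex-2-en-1-ylidene]acetaldehyde; 13 2-(triphenylphosphoranylidene)propanal
Product: 14 (2E,4E)-4-[(4S)-4-hydroxy-2,6,6-trimethylcyclohex-2-en-1-ylidene]-2-methylbut-2-enal
Conditions: toluene, 90 °C
Reagents that add atoms: none
Why: Wittig olefination with a stabilised formyl ylide should be E-selective for the new trisubstituted C8=C9 bond and stop after one homologation, because the α-methyl enal formed is less reactive than 12.

Step 5
Reactants: 15 3-methylpent-1-en-4-yn-3-ol (2 equiv)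
Product: 16 3,8-dimethyldeca-1,9-diene-4,6-diyne-3,8-diol
Conditions: CuCl (10 mol%), TMEDA, O2 (1 atm), acetone, rt
Reagents that add atoms: none
Why: Glaser–Hay oxidative homocoupling joins two molecules of 15 at their terminal alkyne carbons (the two acetylenic hydrogens leave as water with O2 as the oxidant), it tolerates the tertiary alcohol and the vinyl group, and the two carbinol centers need no control because both are destroyed in step 7.

Step 6
Reactants: 16 3,8-dimethyldeca-1,9-diene-4,6-diyne-3,8-diol
Product: 17 (4E,6E)-3,8-dimethyldeca-1,4,6,9-tetraene-3,8-diol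
Conditions: LiAlH4, THF, 0 °C to reflux
Reagents that add atoms: none
Why: Hydroxyl-directed trans-hydroalumination of each propargylic triple bond (LiAlH4 reduction of propargylic alcohols) should give the (4E,6E)-diene and leave the isolated vinyl groups alone.

Step 7
Reactants: 17 (4E,6E)-3,8-dimethyldeca-1,4,6,9-tetraene-3,8-diol
Product: 18 [(2E,4E,6E,8E)-3,8-dimethyldeca-2,4,6,8-tetraene-1,10-diyl]bis(triphenylphosphonium) dibromide
Conditions: Ph3P·HBr (2.1 equiv), CH2Cl2, rt
Reagents that add atoms: triphenylphosphine hydrobromide, [Br-].[PH+](c1ccccc1)(c1ccccc1)c1ccccc1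
Why: Ionisation of each tertiary vinyl carbinol and capture of the delocalised cation by triphenylphosphine at the primary terminus (the allylic transposition by which vinyl carbinols are turned into allylic phosphonium salts) should give the fully conjugated bis-salt, and any Z isomer at the new trisubstituted bonds is corrected in the final equilibration.

Step 8
Reactants: 14 (2E,4E)-4-[(4S)-4-hydroxy-2,6,6-trimethylcyclohex-2-en-1-ylidene]-2-methylbut-2-enal (2 equiv); 18 [(2E,4E,6E,8E)-3,8-dimethyldeca-2,4,6,8-tetraene-1,10-diyl]bis(triphenylphosphonium) dibromide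
Product: 20 (3S,3'S,6E,6'E)-4',5'-didehydro-4,5'-retro-β,β-carotene-3,3'-diol (eschscholtzxanthin; target), via bis-ylide 19 (not isolated)
Conditions: NaOMe, MeOH/CH2Cl2, 0 °C to rt, Ar, dark; then n-heptane, reflux; crystallisation
Reagents that add atoms: none
Why: The twofold Wittig reaction of an allylic bis-ylide with an α-methyl enal (the usual end-to-centre carotenoid assembly) forms C10=C11 and C10'=C11' in the presence of the free (S)-carbinols, and thermal equilibration should convert Z isomers into the all-E (6E,6'E) polyene.

Compound list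
1 | 3-bromo-2,2-dimethylpropanoic acid | OC(=O)C(C)(C)CBr | starting material
2 | 3-bromo-2,2-dimethylpropanoyl chloride | ClC(=O)C(C)(C)CBr | intermediate
3 | 1-bromo-2,2-dimethylpentan-3-one | CCC(=O)C(C)(C)CBr | intermediate
4 | 2,2-diethoxyacetaldehyde | CCOC(OCC)C=O | starting material
5 | (2,2-dimethyl-3-oxopentyl)zinc bromide | CCC(=O)C(C)(C)C[Zn]Br | intermediate
6 | (2,2-dimethyl-3-oxopentyl)tri(propan-2-yloxy)titanium | CCC(=O)C(C)(C)C[Ti](OC(C)C)(OC(C)C)OC(C)C | intermediate
7 | (6S)-7,7-diethoxy-6-hydroxy-4,4-dimethylheptan-3-one | CCC(=O)C(C)(C)C[C@H](O)C(OCC)OCC | intermediate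
8 | (4S)-4-hydroxy-2,6,6-trimethylcyclohex-2-en-1-one | CC1=C[C@@H](O)CC(C)(C)C1=O | intermediate
9 | (Z)-1-bromo-2-ethoxyethene | CCO/C=C\Br | starting material
10 | (Z)-(2-ethoxyethenyl)lithium | CCO/C=C\[Li] | intermediate
11 | (4S)-1-[(Z)-2-ethoxyethenyl]-2,6,6-trimethylcyclohex-2-ene-1,4-diol (both C1 epimers) | CCO/C=C\C1(O)C(C)=C[C@@H](O)CC1(C)C | intermediate
12 | (2E)-2-[(4S)-4-hydroxy-2,6,6-trimethylcyclohex-2-en-1-ylidene]acetaldehyde | CC1=C[C@@H](O)CC(C)(C)\C1=C/C=O | intermediate
13 | 2-(triphenylphosphoranylidene)propanal | CC(C=O)=P(c1ccccc1)(c1ccccc1)c1ccccc1 | starting material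
14 | (2E,4E)-4-[(4S)-4-hydroxy-2,6,6-trimethylcyclohex-2-en-1-ylidene]-2-methylbut-2-enal | CC1=C[C@@H](O)CC(C)(C)\C1=C/C=C(C)/C=O | intermediate
15 | 3-methylpent-1-en-4-yn-3-ol (racemic) | C#CC(C)(O)C=C | starting material
16 | 3,8-dimethyldeca-1,9-diene-4,6-diyne-3,8-diol (diastereomer mixture) | C=CC(C)(O)C#CC#CC(C)(O)C=C | intermediate
17 | (4E,6E)-3,8-dimethyldeca-1,4,6,9-tetraene-3,8-diol (diastereomer mixture) | C=CC(C)(O)/C=C/C=C/C(C)(O)C=C | intermediate
18 | [(2E,4E,6E,8E)-3,8-dimethyldeca-2,4,6,8-tetraene-1,10-diyl]bis(triphenylphosphonium) dibromide | C(/C=C(C)/C=C/C=C/C(C)=C/C[P+](c1ccccc1)(c1ccccc1)c1ccccc1)[P+](c1ccccc1)(c1ccccc1)c1ccccc1.[Br-].[Br-] | intermediate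
19 | [(2E,4E,6E,8E)-3,8-dimethyldeca-2,4,6,8-tetraene-1,10-diylidene]bis(triphenylphosphorane) | C(/C=C(C)/C=C/C=C/C(C)=C/C=P(c1ccccc1)(c1ccccc1)c1ccccc1)=P(c1ccccc1)(c1ccccc1)c1ccccc1 | intermediate
20 | (3S,3'S,6E,6'E)-4',5'-didehydro-4,5'-retro-β,β-carotene-3,3'-diol | CC1=C[C@@H](O)CC(C)(C)\C1=C/C=C(C)/C=C/C=C(C)/C=C/C=C/C(C)=C/C=C/C(C)=C/C=C1/C(C)=C[C@@H](O)CC1(C)C | target

Total step count: 8. Longest linear sequence: 5 steps (steps 1, 2, 3, 4, 8). Steps 5–7 form the convergent branch.

Steps most likely to fail

Step 2. Achiral zinc and lithium halide species may promote a background addition that erodes the enantioselectivity. The chelated homoenolate may transfer its alkyl group slowly. The α-hydroxy aldehyde freed on acetal hydrolysis may enolise, and so racemise or isomerise to the hydroxy ketone, before the aldol closure. The fallback uses known chemistry and sets the stereocenter by ketone reduction instead of C–C bond formation. It sets out from 3: the homoenolates 5 and 6 are made as before and added to 4 without the chiral ligand (THF, −20 °C) to give racemic 7,7-diethoxy-6-hydroxy-4,4-dimethylheptan-3-one F1. Treatment with 2 M HCl closes it to racemic 4-hydroxy-2,6,6-trimethylcyclohex-2-en-1-one F2. MnO2 in CH2Cl2 oxidises the allylic alcohol to 2,6,6-trimethylcyclohex-2-ene-1,4-dione F3. Asymmetric transfer hydrogenation with RuCl(p-cymene)[(S,S)-TsDPEN] in HCO2H/Et3N should reduce the less hindered carbonyl, and the route is rejoined at 8.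

Step 3. Addition to the hindered carbonyl may be slow, so that γ-deprotonation of the enone competes. On acid treatment the allylic cation may be captured in the ring, or a 6E/6Z mixture may form. The fallback sets out from 8: ethynylmagnesium bromide (3 equiv, THF, 0 °C) adds to the ketone to give (4S)-1-ethynyl-2,6,6-trimethylcyclohex-2-ene-1,4-diol F4. A Meyer–Schuster rearrangement (MoO2(acac)2, Ph3PAuCl, AgOTf, toluene, rt) then gives the enal; the competing Rupe pathway is closed because neither carbon next to C6 carries hydrogen. The route is rejoined at 12.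

Step 8. The second olefination may stall at the mono-adduct. E/Z mixtures at C10=C11, C12=C13 and C6=C7, together with the light and air sensitivity of the dodecaene, may lower the recovery of the all-E isomer. The fallback replaces the ylide by a phosphonate carbanion and sets out from 17: PBr3 (Et2O, −10 °C) gives, with allylic transposition, (2E,4E,6E,8E)-1,10-dibromo-3,8-dimethyldeca-2,4,6,8-tetraene F5. An Arbuzov reaction with P(OEt)3 (120 °C) gives tetraethyl [(2E,4E,6E,8E)-3,8-dimethyldeca-2,4,6,8-tetraene-1,10-diyl]bis(phosphonate) F6. A twofold Horner–Wadsworth–Emmons reaction with 14 (NaH, THF, 0 °C to rt), which should be more E-selective, rejoins the route at 20.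

Further compounds
F1 | step 2 | racemic 7,7-diethoxy-6-hydroxy-4,4-dimethylheptan-3-one | CCC(=O)C(C)(C)CC(O)C(OCC)OCC
F2 | step 2 | racemic 4-hydroxy-2,6,6-trimethylcyclohex-2-en-1-one | CC1=CC(O)CC(C)(C)C1=O
F3 | step 2 | 2,6,6-trimethylcyclohex-2-ene-1,4-dione | CC1=CC(=O)CC(C)(C)C1=O
F4 | step 3 | (4S)-1-ethynyl-2,6,6-trimethylcyclohex-2-ene-1,4-diol | C#CC1(O)C(C)=C[C@@H](O)CC1(C)C
F5 | step 8 | (2E,4E,6E,8E)-1,10-dibromo-3,8-dimethyldeca-2,4,6,8-tetraene | BrC/C=C(C)/C=C/C=C/C(C)=C/CBr
F6 | step 8 | tetraethyl [(2E,4E,6E,8E)-3,8-dimethyldeca-2,4,6,8-tetraene-1,10-diyl]bis(phosphonate) | CCOP(=O)(OCC)C/C=C(C)/C=C/C=C/C(C)=C/CP(=O)(OCC)OCC
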